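**Retrosynthetic overview**

1. The target is robinetinidol-(4α→8)-epigallocatechin 3-O-gallate. The last disconnections are the twelve benzyl ethers and then the interflavanyl C4–C8 bond. That bond is made by SN1 Friedel–Crafts attack of octa-O-benzyl-EGCG (C8 of its phloroglucinol ring D) on the C4 cation of a 4-alkoxy-robinetinidol, with the C3 hydroxyl directing 3,4-trans. The lower unit comes from (−)-epigallocatechin by fivefold benzylation and galloylation with 3,4,5-tris(benzyloxy)benzoic acid.
2. The C4 oxygen comes from DDQ oxidation of the benzylic CH2 para to the 7-benzyloxy group of ring A. C3–OH and C2–H come together from one cis, anti-Markovnikov asymmetric hydroboration of the C2=C3 enol ether of a flav-2-ene.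
3. Ring C of the upper unit is closed by making C2=C3 through a titanium-alkylidene olefinic ester cyclization. The enabling feature is that C2 is bonded to the ring oxygen O1 (a phenol oxygen of ring A) and to aromatic ring B, so it is a masked carbonyl carbon of an aryl 3,4,5-trioxybenzoate, while C3–C4 is an allyl side chain ortho to O1 on ring A.
4. Order of ring formation: all aromatic rings and the lower pyran ring are bought (4-(benzyloxy)-2-hydroxybenzaldehyde, 3,4,5-tris(benzyloxy)benzoic acid, (−)-epigallocatechin); the upper pyran ring C is the only ring built.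

Key step: step 5

Remark on the chemistry: the C4 configuration of 14 does not matter, because C4 is ionised again in step 10; 14 is written as the 4β (4S) epimer expected from axial attack of the alcohol anti to the C2 aryl group.

**Route**

Step 1
Reactants: 1 4-(benzyloxy)-2-hydroxybenzaldehyde
Product: 2 tert-butyl 5-(benzyloxy)-2-formylphenyl carbonate
Conditions: Boc2O, iPr2NEt, DMAP (cat.), CH2Cl2, 0 °C → rt
Reagents that add atoms: di-tert-butyl dicarbonate, CC(C)(C)OC(=O)OC(=O)OC(C)(C)C
Why: DMAP-catalysed acylation of the phenol by Boc2O gives the aryl tert-butyl carbonate that later serves as the leaving group for quinone methide formation, and no stereocentre is involved.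

Step 2
Reactants: 2 tert-butyl 5-(benzyloxy)-2-formylphenyl carbonate
Product: 3 tert-butyl 5-(benzyloxy)-2-(hydroxymethyl)phenyl carbonate
Conditions: BH3·THF, THF, 0 °C; then MeOH, H2O
Reagents that add atoms: none
Why: Chemoselective borane reduction of the aldehyde gives the benzylic alcohol, and borane is chosen because a neutral alkoxyborane, unlike a metal alkoxide, should not trigger premature transfer of the carbonate group; no stereocentre is formed.

Step 3
Reactants: 3 tert-butyl 5-(benzyloxy)-2-(hydroxymethyl)phenyl carbonate; 4 vinylmagnesium bromide (CH2=CHMgBr)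
Product: 6 2-allyl-5-(benzyloxy)phenol, via o-quinone methide 5 (not isolated)
Conditions: CH2=CHMgBr (2.5 equiv), THF, −78 °C → rt; then 1 M HCl
Reagents that add atoms: none
Why: Anionic ortho-quinone methide generation followed by conjugate addition, in which deprotonation of the alcohol, O-to-O transfer of the carbonate and β-elimination of tert-butyl carbonate generate 5, and 1,4-addition of a second equivalent of the vinyl Grignard reagent to its exocyclic CH2 restores the arene with the allyl group ortho to the free phenol; no stereocentre is formed.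

Step 4
Reactants: 6 2-allyl-5-(benzyloxy)phenol; 7 3,4,5-tris(benzyloxy)benzoic acid
Product: 8 2-allyl-5-(benzyloxy)phenyl 3,4,5-tris(benzyloxy)benzoate
Conditions: DIC, DMAP (cat.), CH2Cl2, rt
Reagents that add atoms: none
Why: Steglich esterification of the phenol with the carbodiimide-activated acid places C2 and ring B on O1 as an aryl ester, and no stereocentre is formed.

Step 5
Reactants: 8 2-allyl-5-(benzyloxy)phenyl 3,4,5-tris(benzyloxy)benzoate
Product: 10 7-(benzyloxy)-2-[3,4,5-tris(benzyloxy)phenyl]-4H-chromene, via titanium alkylidene 9 (not isolated)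
Conditions: TiCl4, TMEDA, Zn, PbCl2 (cat.), CH3CHBr2, THF/CH2Cl2, 0 → 65 °C
Reagents that add atoms: none
Why: Zn reduces TiCl4 in the presence of CH3CHBr2 and TMEDA to a nucleophilic titanium ethylidene, which exchanges with the terminal alkene of 8 (propene leaves) to give alkylidene 9 with the metal on C3, and 9 then adds to the neighbouring ester C=O by [2+2] cycloaddition and cycloreverts to the C2=C3 enol ether and a Ti=O unit. The closest known reaction type is the olefinic ester cyclization with the Takai–Utimoto titanium alkylidene reagent, a ring-closing carbonyl–olefin metathesis that turns ω-alkenyl esters into six- and seven-membered cyclic enol ethers. Ring C closes as a six-membered ring by intramolecular carbonyl olefination between C3 and the ester carbon C2, and if ester ethylidenation came first, ring-closing metathesis of that enol ether with the allyl group would lead to the same product. No stereocentre is created; the step fixes the double bond inside ring C at C2=C3, conjugated with ring B, which is the precondition for setting C2 and C3 together in step 6. The selectivity needed is ring closure over simple ethylidenation of the ester and over migration of the allyl double bond, together with tolerance of four benzyl ethers; the ortho arrangement of allyl and acyloxy groups on ring A holds C3 within reach of C2 for a strain-free six-membered ring, the acyl part has no α-hydrogen to enolise, and benzyl ethers are inert to this reagent.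

Step 6
Reactants: 10 7-(benzyloxy)-2-[3,4,5-tris(benzyloxy)phenyl]-4H-chromene
Product: 12 (2R,3S)-7-(benzyloxy)-2-[3,4,5-tris(benzyloxy)phenyl]chroman-3-ol, via organoborane 11 (not isolated)
Conditions: (IpcBH2)2·TMEDA [from (+)-α-pinene], BF3·OEt2, THF, rt; then 10, −25 °C; then NaOH, H2O2, 0 °C → rt
Reagents that add atoms: hydrogen peroxide, OO
Why: Asymmetric hydroboration–oxidation with monoisopinocampheylborane, in which boron adds to C3 (β to the ring oxygen and non-benzylic) and hydrogen to C2 on the same face so that the C2 aryl group and the C3 oxygen end up trans, the isopinocampheyl group from (+)-α-pinene selects the alkene face by analogy with 1-arylcycloalkenes, which give (1S,2R)-trans-2-arylcycloalkanols (the reagent from (−)-α-pinene would be used should the enol ether oxygen invert this preference), and oxidation with retention at C3 delivers the (2R,3S) alcohol.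

Step 7
Reactants: 12 (2R,3S)-7-(benzyloxy)-2-[3,4,5-tris(benzyloxy)phenyl]chroman-3-ol
Product: 14 (2R,3S,4S)-7-(benzyloxy)-4-(2-ethoxyethoxy)-2-[3,4,5-tris(benzyloxy)phenyl]chroman-3-ol, via C4 benzylic cation 13 (not isolated)
Conditions: DDQ, 2-ethoxyethanol, 4 Å MS, CH2Cl2, rt
Reagents that add atoms: 2-ethoxyethanol, CCOCCO
Why: DDQ oxidation of the benzylic C4–H, where hydride abstraction is eased by the para 7-benzyloxy group and the ortho ring oxygen of ring A, gives cation 13, which is trapped by 2-ethoxyethanol as is known for benzylated flavan-3-ols; the new C4 centre is expected to arise from axial attack anti to the C2 aryl group (4β).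

Step 8
Reactants: 15 (−)-epigallocatechin
Product: 16 (2R,3R)-5,7-bis(benzyloxy)-2-[3,4,5-tris(benzyloxy)phenyl]chroman-3-ol (penta-O-benzyl-epigallocatechin)
Conditions: BnBr (5.5 equiv), K2CO3, DMF, 0 °C → rt, N2, dark
Reagents that add atoms: benzyl bromide, BrCc1ccccc1
Why: Fivefold Williamson etherification, in which K2CO3 deprotonates only the five phenols and leaves the secondary C3 alcohol untouched, and the low temperature and exclusion of oxygen should suppress base-induced epimerisation at C2, so the natural (2R,3R) stereocentres are kept.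

Step 9
Reactants: 16 (2R,3R)-5,7-bis(benzyloxy)-2-[3,4,5-tris(benzyloxy)phenyl]chroman-3-ol; 7 3,4,5-tris(benzyloxy)benzoic acid
Product: 17 octa-O-benzyl-EGCG, (2R,3R)-5,7-bis(benzyloxy)-2-[3,4,5-tris(benzyloxy)phenyl]chroman-3-yl 3,4,5-tris(benzyloxy)benzoate
Conditions: DIC, DMAP, CH2Cl2, rt
Reagents that add atoms: none
Why: Steglich esterification of the axial C3 hydroxyl with the carbodiimide-activated tri-O-benzylgallic acid, a standard galloylation of benzylated flavan-3-ols in which the C3–O bond is not broken, so C3 keeps its configuration.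

Step 10
Reactants: 14 (2R,3S,4S)-7-(benzyloxy)-4-(2-ethoxyethoxy)-2-[3,4,5-tris(benzyloxy)phenyl]chroman-3-ol; 17 octa-O-benzyl-EGCG
Product: 18 (2R,3R)-5,7-bis(benzyloxy)-8-{(2R,3S,4S)-7-(benzyloxy)-3-hydroxy-2-[3,4,5-tris(benzyloxy)phenyl]chroman-4-yl}-2-[3,4,5-tris(benzyloxy)phenyl]chroman-3-yl 3,4,5-tris(benzyloxy)benzoate
Conditions: 17 (3 equiv), TMSOTf (cat.), CH2Cl2, −78 → −40 °C; then Et3N
Reagents that add atoms: none
Why: Lewis-acid-promoted SN1 Friedel–Crafts alkylation (the biomimetic proanthocyanidin condensation), in which TMSOTf ionises the C4 ether of 14 back to the benzylic cation 13 that step 7 passes through, the most nucleophilic position of 17 (C8 of ring D, used in excess to outcompete self-condensation) attacks it, and the nucleophile enters on the face opposite the C3 hydroxyl group, which should set C4 as 4α (3,4-trans, 4S) as is usual for 2,3-trans-flavan-4-yl cations.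

Step 11
Reactants: 18 dodeca-O-benzyl dimer (name as in step 10)
Product: 19 robinetinidol-(4α→8)-epigallocatechin 3-O-gallate
Conditions: H2 (1 atm), Pd(OH)2/C, THF/MeOH/H2O, rt
Reagents that add atoms: none
Why: Catalytic hydrogenolysis of the twelve benzyl ethers over Pd(OH)2 on carbon under neutral conditions, which are known to spare the interflavanyl C4–C8 bond, the benzylic C2–O1 ether bonds and the gallate ester of benzylated proanthocyanidins, so all five stereocentres are carried through unchanged.

**Compound list**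

1 | 4-(benzyloxy)-2-hydroxybenzaldehyde | O=Cc1ccc(OCc2ccccc2)cc1O | starting material
2 | tert-butyl 5-(benzyloxy)-2-formylphenyl carbonate | CC(C)(C)OC(=O)Oc1cc(OCc2ccccc2)ccc1C=O | intermediate
3 | tert-butyl 5-(benzyloxy)-2-(hydroxymethyl)phenyl carbonate | CC(C)(C)OC(=O)Oc1cc(OCc2ccccc2)ccc1CO | intermediate
4 | vinylmagnesium bromide (CH2=CHMgBr) | C=C[Mg]Br | starting material
5 | 3-(benzyloxy)-6-methylidenecyclohexa-2,4-dien-1-one (o-quinone methide, not isolated) | O=C1C=C(OCc2ccccc2)C=CC1=C | intermediate
6 | 2-allyl-5-(benzyloxy)phenol | C=CCc1ccc(OCc2ccccc2)cc1O | intermediate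
7 | 3,4,5-tris(benzyloxy)benzoic acid | OC(=O)c1cc(OCc2ccccc2)c(OCc2ccccc2)c(OCc2ccccc2)c1 | starting material
8 | 2-allyl-5-(benzyloxy)phenyl 3,4,5-tris(benzyloxy)benzoate | C=CCc1ccc(OCc2ccccc2)cc1OC(=O)c1cc(OCc2ccccc2)c(OCc2ccccc2)c(OCc2ccccc2)c1 | intermediate
9 | titanium alkylidene Cl2Ti=CH–CH2–aryl of ester 8, TMEDA-ligated (not isolated) | Cl[Ti](Cl)=CCc1ccc(OCc2ccccc2)cc1OC(=O)c1cc(OCc2ccccc2)c(OCc2ccccc2)c(OCc2ccccc2)c1 | intermediate
10 | 7-(benzyloxy)-2-[3,4,5-tris(benzyloxy)phenyl]-4H-chromene | C1=C(c2cc(OCc3ccccc3)c(OCc3ccccc3)c(OCc3ccccc3)c2)Oc2cc(OCc3ccccc3)ccc2C1 | intermediate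
11 | isopinocampheyl[(2S,3S)-7-(benzyloxy)-2-[3,4,5-tris(benzyloxy)phenyl]chroman-3-yl]borane (2,3-trans, same spatial arrangement as 12; not isolated) | C[C@@H]1[C@H]2C[C@H](C2(C)C)C[C@H]1B[C@H]1Cc2ccc(OCc3ccccc3)cc2O[C@@H]1c1cc(OCc2ccccc2)c(OCc2ccccc2)c(OCc2ccccc2)c1 | intermediate
12 | (2R,3S)-7-(benzyloxy)-2-[3,4,5-tris(benzyloxy)phenyl]chroman-3-ol (tetra-O-benzylrobinetinidol) | O[C@H]1Cc2ccc(OCc3ccccc3)cc2O[C@@H]1c1cc(OCc2ccccc2)c(OCc2ccccc2)c(OCc2ccccc2)c1 | intermediate
13 | C4 benzylic cation of 12 (2,3-trans, stabilised by the 7-benzyloxy group; not isolated) | O[C@H]1[CH+]c2ccc(OCc3ccccc3)cc2O[C@@H]1c1cc(OCc2ccccc2)c(OCc2ccccc2)c(OCc2ccccc2)c1 | intermediate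
14 | (2R,3S,4S)-7-(benzyloxy)-4-(2-ethoxyethoxy)-2-[3,4,5-tris(benzyloxy)phenyl]chroman-3-ol | CCOCCO[C@H]1c2ccc(OCc3ccccc3)cc2O[C@H](c2cc(OCc3ccccc3)c(OCc3ccccc3)c(OCc3ccccc3)c2)[C@H]1O | intermediate
15 | (−)-epigallocatechin, (2R,3R) | O[C@@H]1Cc2c(O)cc(O)cc2O[C@@H]1c1cc(O)c(O)c(O)c1 | starting material
16 | penta-O-benzyl-epigallocatechin: (2R,3R)-5,7-bis(benzyloxy)-2-[3,4,5-tris(benzyloxy)phenyl]chroman-3-ol | O[C@@H]1Cc2c(OCc3ccccc3)cc(OCc3ccccc3)cc2O[C@@H]1c1cc(OCc2ccccc2)c(OCc2ccccc2)c(OCc2ccccc2)c1 | intermediate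
17 | octa-O-benzyl-EGCG: (2R,3R)-5,7-bis(benzyloxy)-2-[3,4,5-tris(benzyloxy)phenyl]chroman-3-yl 3,4,5-tris(benzyloxy)benzoate | O=C(O[C@@H]1Cc2c(OCc3ccccc3)cc(OCc3ccccc3)cc2O[C@@H]1c1cc(OCc2ccccc2)c(OCc2ccccc2)c(OCc2ccccc2)c1)c1cc(OCc2ccccc2)c(OCc2ccccc2)c(OCc2ccccc2)c1 | intermediate
18 | dodeca-O-benzyl dimer: (2R,3R)-5,7-bis(benzyloxy)-8-{(2R,3S,4S)-7-(benzyloxy)-3-hydroxy-2-[3,4,5-tris(benzyloxy)phenyl]chroman-4-yl}-2-[3,4,5-tris(benzyloxy)phenyl]chroman-3-yl 3,4,5-tris(benzyloxy)benzoate | O=C(O[C@@H]1Cc2c(OCc5ccccc5)cc(OCc5ccccc5)c([C@@H]3c4ccc(OCc5ccccc5)cc4O[C@H](c4cc(OCc5ccccc5)c(OCc5ccccc5)c(OCc5ccccc5)c4)[C@H]3O)c2O[C@@H]1c1cc(OCc5ccccc5)c(OCc5ccccc5)c(OCc5ccccc5)c1)c1cc(OCc5ccccc5)c(OCc5ccccc5)c(OCc5ccccc5)c1 | intermediate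
19 | robinetinidol-(4α→8)-epigallocatechin 3-O-gallate: (2R,3R)-5,7-dihydroxy-8-[(2R,3S,4S)-3,7-dihydroxy-2-(3,4,5-trihydroxyphenyl)chroman-4-yl]-2-(3,4,5-trihydroxyphenyl)chroman-3-yl 3,4,5-trihydroxybenzoate | O=C(O[C@@H]1Cc2c(O)cc(O)c([C@@H]3c4ccc(O)cc4O[C@H](c4cc(O)c(O)c(O)c4)[C@H]3O)c2O[C@@H]1c1cc(O)c(O)c(O)c1)c1cc(O)c(O)c(O)c1 | target

**Step count and risks**

Total step count: 11. Longest linear sequence: 9 steps (steps 1–7, 10 and 11; steps 8 and 9 form the two-step side branch).

Steps most likely to fail:

Step 5. The titanium ethylidene may olefinate the ester without the ring then closing, low-valent titanium may cleave the aryl ester reductively, or the allyl double bond may migrate into conjugation before closure. The fallback separates olefination from ring closure and uses ruthenium-catalysed metathesis. It sets out from 8: methylenation of the ester carbonyl with dimethyltitanocene Cp2TiMe2 (toluene, 70 °C) should give the enol ether 2-allyl-5-(benzyloxy)phenyl 1-[3,4,5-tris(benzyloxy)phenyl]ethenyl ether F1. Ring-closing enol ether–olefin metathesis of F1 with second-generation Grubbs catalyst (H2IMes)(PCy3)Cl2Ru=CHPh (toluene, 70 °C) expels ethene and rejoins the route at 10.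

Step 6. The chiral borane may discriminate poorly between the two faces of this aryl enol ether, which would give the alcohol in low enantiomeric purity. The fallback replaces reagent control by an enzymatic resolution. It sets out from 10: hydroboration with achiral BH3·SMe2 followed by NaOH/H2O2 should give the racemic trans alcohol, that is 12 together with its enantiomer (2S,3R)-7-(benzyloxy)-2-[3,4,5-tris(benzyloxy)phenyl]chroman-3-ol F2. Kinetic resolution with a lipase (Burkholderia cepacia lipase, vinyl acetate, tert-butyl methyl ether) is expected, by the empirical rule for lipase acylation of secondary alcohols, to acetylate the (3R) enantiomer to (2S,3R)-7-(benzyloxy)-2-[3,4,5-tris(benzyloxy)phenyl]chroman-3-yl acetate F3 and to leave 12 unreacted, where the route is rejoined.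

Step 10. The nucleophile may attack the cation from the face of the C3 hydroxyl (loss of 3,4-trans selectivity), and self-condensation of the electrophile may compete. The fallback moves stereocontrol from the free hydroxyl to anchimeric participation by a removable ester. It sets out from 14: esterification of the C3 hydroxyl with levulinic acid (DIC, DMAP, CH2Cl2) should give (2R,3S,4S)-7-(benzyloxy)-4-(2-ethoxyethoxy)-2-[3,4,5-tris(benzyloxy)phenyl]chroman-3-yl 4-oxopentanoate F4. In the TMSOTf-promoted coupling of F4 with 17 the neighbouring acyloxy group shields the β face of C4, so that only α attack remains and the product should be the 3-O-levulinoyl dodeca-O-benzyl dimer F5. Hydrazine acetate (pyridine/AcOH, rt) removes the levulinoyl group from F5 while the hindered gallate and the benzyl ethers stay, and the route is rejoined at 18.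

Further compounds
F1 | step 5 | 2-allyl-5-(benzyloxy)phenyl 1-[3,4,5-tris(benzyloxy)phenyl]ethenyl ether | C=CCc1ccc(OCc2ccccc2)cc1OC(=C)c1cc(OCc2ccccc2)c(OCc2ccccc2)c(OCc2ccccc2)c1
F2 | step 6 | (2S,3R)-7-(benzyloxy)-2-[3,4,5-tris(benzyloxy)phenyl]chroman-3-ol (enantiomer of 12) | O[C@@H]1Cc2ccc(OCc3ccccc3)cc2O[C@H]1c1cc(OCc2ccccc2)c(OCc2ccccc2)c(OCc2ccccc2)c1
F3 | step 6 | (2S,3R)-7-(benzyloxy)-2-[3,4,5-tris(benzyloxy)phenyl]chroman-3-yl acetate | CC(=O)O[C@@H]1Cc2ccc(OCc3ccccc3)cc2O[C@H]1c1cc(OCc2ccccc2)c(OCc2ccccc2)c(OCc2ccccc2)c1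
F4 | step 10 | (2R,3S,4S)-7-(benzyloxy)-4-(2-ethoxyethoxy)-2-[3,4,5-tris(benzyloxy)phenyl]chroman-3-yl 4-oxopentanoate | CCOCCO[C@H]1c2ccc(OCc3ccccc3)cc2O[C@H](c2cc(OCc3ccccc3)c(OCc3ccccc3)c(OCc3ccccc3)c2)[C@H]1OC(=O)CCC(C)=O
F5 | step 10 | 3-O-levulinoyl derivative of 18 (levulinate on the C3 oxygen of the upper unit) | O=C(O[C@@H]1Cc2c(OCc5ccccc5)cc(OCc5ccccc5)c([C@@H]3c4ccc(OCc5ccccc5)cc4O[C@H](c4cc(OCc5ccccc5)c(OCc5ccccc5)c(OCc5ccccc5)c4)[C@H]3OC(=O)CCC(C)=O)c2O[C@@H]1c1cc(OCc5ccccc5)c(OCc5ccccc5)c(OCc5ccccc5)c1)c1cc(OCc5ccccc5)c(OCc5ccccc5)c(OCc5ccccc5)c1
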